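1. The amounts of mono adduct in both earlier runs rise to a peak and then fall, so I reckon the end of theta as a point on that fall.

| flask | starting material | partner | remark | time |
|---|---|---|---|---|
| grey | 0.80 M | 0.58 M | run made earlier |  |
| violet | 0.80 M | 2.2 M | run made earlier |  |
| theta | 0.80 M | 0.800 M |  | 2.0 h |
| epsilon | 0.80 M | 2.00 M |  | 2.0 h |
| alpha | 0.80 M | 0.400 M |  | 2.0 h |

| grey: time / min | grey: mono adduct / % | violet: time / min | violet: mono adduct / % |
|---|---|---|---|
| 8.00 | 7.4 | 5.00 | 16.0 |
| 20.0 | 12.9 | 12.0 | 25.4 |
| 40.0 | 11.5 | 25.0 | 24.8 |
| 60.0 | 8.7 | 60.0 | 13.4 |

(readings scatter by 1 percentage point)

1. which of these holds the largest part of the starting material at the end of theta (mono adduct / double product / starting material)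
2. which of these holds the largest part of the starting material at the end of epsilon (mono adduct / double product / starting material)
3. which of these holds the largest part of the starting material at the end of alpha (mono adduct / double product / starting material)
4. amount of mono adduct at the end of theta, in percent of the starting material charged

- the earlier runs were read with a standard deviation of 1 percentage point
- reactions considered so far: partner -> decomposed reagent; mono adduct -> over-reaction product; mono adduct <-> isomer of the product; partner + mono adduct -> double product + released group; starting material + partner -> mono adduct + released group

2. Two times set my estimate. From grey's last two readings I read 71.7 min, the fall time, meaning the time in which mono adduct would drop by a factor e if it went on falling as it does between those two readings. This is a reading and carries the scatter.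

3. The second time is the wait from the last readings to the end of theta, 60.0 min. Assuming an exponential fall, their ratio of 0.837 leaves a fraction 0.433.

4. Theta's partner charge is more than grey's and less than violet's, so I carry both last readings forward. Grey gives 3.77% and violet 5.80%. I commit to the middle, 4.78%, which is above the forecast's value.

5. The forecast names starting material for theta, starting material for epsilon and starting material for alpha, and gives 3.8% of mono adduct in theta, within 2% to 6.5%: “Product is split among several sinks, so starting material likely stays largest in all three.”

6. Theta ends with starting material largest at 43.8%, and alpha with starting material at 67.6%, but epsilon ends with double product at 35.7%, so the forecast fails there. Theta's mono adduct is 5.60%, inside my span.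

    partner → decomposed reagent (k = 0.00400 min⁻¹)
    mono adduct → over-reaction product (k = 0.0130 min⁻¹)
    mono adduct ⇌ isomer of the product (K = 15.0, k = 0.0220 min⁻¹)
    partner + mono adduct → double product + released group (k = 0.0210 L mol⁻¹ min⁻¹)
    starting material + partner → mono adduct + released group (k = 0.0210 L mol⁻¹ min⁻¹)

7. In theta, the half-life of mono adduct by its forward step to the isomer of the product, 0.53 h, is short against 2.0 h. At the end of theta, the isomer of the product holds 25.1% against 5.60% of mono adduct. As an estimate, the fall time takes theta's 11.8% at 1.00 h to 5.11% at the end.

8. For theta stopped at 50 min, the fall time gives as estimates 10.0% from grey's reading at 40.0 min and 17.5% from violet's at 25.0 min. The computed flask holds 13.2%.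

The data are simulated with made-up constants; noise was put on by code.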